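**Retrosynthetic overview**

1. Numbering: unit A is the half with C6 and C7 in the cyclobutane (C1, O2, C3, C3a, C4–C7, C7a, chain C8–C11); unit B (primed) has C3a' and C7a' in the cyclobutane. Ring A = carbocycle of unit A, ring B = its lactone, ring C = cyclobutane, ring D = carbocycle of unit B, ring E = its lactone.
2. Ring B is made last (C7a–C1 and C1–O2) by carbonylative enol lactonisation of a C7a vinyl triflate carrying the C3 pentanoyl group; both derive from a ring A ketone at C7a.
3. Ring E is closed before that at C7a'–C1'. C7a' lies between C7', which ends as an alkene carbon and can carry a ketone that makes C7a' an enolate carbon, and C3a', whose C3' substituent carries O2'. A (Z)-enol phenyl carbonate on O2' is then acylated by the C7a' enolate in a five-membered closure. Because rings C, D and E share the C3a'–C7a' bond (a [4.3.2]propellane), closure can only be cis and the C7a' configuration of the precursor is erased (stereoconvergent).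
4. Ring C comes from an intramolecular enone–alkene [2+2] photocycloaddition of a cyclohexenyl ester. Its ester carbonyl becomes C3' and its alkoxy oxygen sits on C7a, whose carbinol centre, from (R)-cyclohex-2-en-1-ol, relays absolute configuration to C6, C7 and C3a' and is later oxidised away.
5. Order of ring formation: rings A and D purchased → ring C with a temporary γ-lactone (step 2) → ring E (step 8) → ring B (step 15).

Key step: step 8

Assumption: acid 1 and enantiopure alcohol 2 are purchased (2 is otherwise available by known asymmetric reduction of cyclohex-2-en-1-one).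

**Step 1**
Reactants: 1 3-oxocyclohex-1-ene-1-carboxylic acid; 2 (R)-cyclohex-2-en-1-ol
Product: 3 (R)-cyclohex-2-en-1-yl 3-oxocyclohex-1-ene-1-carboxylate
Conditions: DCC, DMAP (cat.), CH2Cl2, 0 °C → rt
Reagents that add atoms: none
Why: Steglich esterification acylates the allylic oxygen without touching the C–O bond of the carbinol carbon, so the R configuration of 2 is carried into 3 unchanged.

**Step 2**
Reactants: 3 (R)-cyclohex-2-en-1-yl 3-oxocyclohex-1-ene-1-carboxylate
Product: 4 keto lactone photoadduct
Conditions: hν (350 nm), CH2Cl2 (5 mM, degassed), rt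
Reagents that add atoms: none
Why: Intramolecular enone–alkene [2+2] photocycloaddition through the triplet enone follows the rule of five for the three-atom tether C3'–O–C7a (C3a'–C7 bond first, then C7a'–C6, straight adduct), and because the five-membered tether ring can only be cis-fused to rings A and C the C7a carbinol centre sets C6, C7 and C3a' (ring A and C3' on one face of ring C, ring D on the other), while C7a' may form as either epimer without consequence.

**Step 3**
Reactants: 4 keto lactone photoadduct
Product: 5 ketal lactone
Conditions: HOCH2CH2OH, p-TsOH (cat.), toluene, reflux (Dean–Stark)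
Reagents that add atoms: ethylene glycol, OCCO
Why: Acid-catalysed dioxolane formation masks the only ketone before organolithium chemistry, and the reversible acidic conditions should also equilibrate C7a' to the cis-fused ring C/ring D epimer through the enol.

**Step 4**
Reactants: 5 ketal lactone
Product: 6 hydroxy butyl ketone
Conditions: n-BuLi (1.05 equiv), THF, −78 °C; then aq. NH4Cl
Reagents that add atoms: n-butyllithium, [Li]CCCC
Why: Organolithium mono-addition to the γ-lactone stops at the tetrahedral lithium alkoxide at −78 °C, and the neopentyl-type ketone released on quench resists a second addition, so C3' becomes the n-butyl ketone and the C7a hydroxyl is freed with no stereocentre involved.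

**Step 5**
Reactants: 6 hydroxy butyl ketone
Product: 7 silyl ether ketone
Conditions: TBSCl, imidazole, DMF, 40 °C
Reagents that add atoms: tert-butyldimethylsilyl chloride, CC(C)(C)[Si](C)(C)Cl
Why: Silyl ether formation takes the secondary C7a hydroxyl of the open hydroxy ketone and drains any cyclic hemiketal form, whose tertiary hydroxyl is too hindered to silylate under these conditions.

**Step 6**
Reactants: 7 silyl ether ketone
Product: 9 Z-enol phenyl carbonate ketal, via lithium Z-enolate 8 (not isolated)
Conditions: LiN(i-Pr)2, THF, −78 °C; then ClCO2Ph, DMPU, −78 → −40 °C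
Reagents that add atoms: phenyl chloroformate, O=C(Cl)Oc1ccccc1
Why: Kinetic deprotonation of a ketone flanked by a quaternary carbon gives the Z(O) enolate (C8' is the only enolisable position and the propyl chain avoids the C3a' substituents), and hard O-acylation by the chloroformate in the presence of DMPU (enol carbonate formation) fixes the Z geometry required at C3'=C8'.

**Step 7**
Reactants: 9 Z-enol phenyl carbonate ketal
Product: 10 Z-enol phenyl carbonate ketone
Conditions: PPTS (cat.), acetone/H2O, 55 °C
Reagents that add atoms: water, O
Why: Mild acid-catalysed ketal hydrolysis liberates the C7' ketone while the secondary TBS ether and the enol aryl carbonate are stable to weak acid.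

**Step 8**
Reactants: 10 Z-enol phenyl carbonate ketone
Product: 12 β-keto enol lactone, via sodium C7a' enolate 11 (not isolated)
Conditions: NaH (1.5 equiv), THF (0.01 M), 0 °C → rt; then aq. NH4Cl
Reagents that add atoms: none
Why: NaH converts ketone 10 into its sodium enolates, which interconvert by proton exchange with ketone not yet deprotonated; only the C7a' enolate 11 can reach the carbonate carbon, and its attack gives a tetrahedral intermediate that expels phenoxide (a far better leaving group than the O2' enolate), forming the C7a'–C1' bond irreversibly. The closest known reaction type is the Dieckmann or Baker–Venkataraman-type intramolecular C-acylation of a ketone enolate by an aryl ester or carbonate. Ring E is closed in a 5-(enolexo)-exo-trig mode. The new quaternary stereocentre C7a' is controlled by C3a': the carbonate hangs from C3' on the face of ring C that also carries ring A, and since rings C, D and E must all share the C3a'–C7a' bond the acyl group can only be delivered to that face, so either C7a' epimer of 10 gives the same product. The step needs C- over O-acylation and reaction at C7a' rather than C6': O-acylation would require a seven-membered ring trans-fused to ring C (or holding an E enolate double bond) and attack from C6' a bridged seven-membered ring, whereas C7a' attack is a strain-free five-membered closure.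

**Step 9**
Reactants: 12 β-keto enol lactone
Product: 14 enol triflate, via potassium C6' enolate 13 (not isolated)
Conditions: KN(SiMe3)2, THF, −78 °C; then PhNTf2, −78 → 0 °C
Reagents that add atoms: N-phenylbis(trifluoromethanesulfonimide), O=S(=O)(N(c1ccccc1)S(=O)(=O)C(F)(F)F)C(F)(F)F
Why: Enol triflate formation is regiospecific because C7a' is now quaternary, so deprotonation can only occur at C6' and O-sulfonylation of that enolate fixes the double bond at C6'=C7'.

**Step 10**
Reactants: 14 enol triflate
Product: 15 silyl ether with complete unit B
Conditions: Pd(OAc)2 (cat.), PPh3, n-Bu3N, HCO2H, DMF, 60 °C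
Reagents that add atoms: none
Why: Palladium-catalysed formate hydrogenolysis of the enol triflate (oxidative addition of zerovalent palladium, formate-to-hydride exchange with loss of CO2, reductive elimination) replaces OTf by H without moving the double bond, which completes unit B.

**Step 11**
Reactants: 15 silyl ether with complete unit B
Product: 16 C7a alcohol
Conditions: HF·pyridine, THF, 0 °C → rt
Reagents that add atoms: none
Why: Fluoride-mediated desilylation under weakly acidic conditions removes the TBS group without the basic conditions that could open the enol lactone.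

**Step 12**
Reactants: 16 C7a alcohol
Product: 17 ring A ketone
Conditions: Dess–Martin periodinane, CH2Cl2, rt
Reagents that add atoms: none
Why: Dess–Martin oxidation of the secondary alcohol under neutral conditions gives the ring A ketone and removes the C7a stereocentre once it has relayed the absolute configuration.

**Step 13**
Reactants: 17 ring A ketone
Product: 18 β-diketone
Conditions: MgBr2·OEt2, i-Pr2NEt, CH3(CH2)3COCl, CH2Cl2, rt
Reagents that add atoms: pentanoyl chloride, CCCCC(=O)Cl
Why: Soft-enolisation C-acylation (a Claisen-type ketone acylation through a reversibly formed magnesium enolate) occurs at the unhindered C3a methylene and not at the ring-fusion methine C7, avoids strong base in the presence of ring E, and creates no stereocentre because C3a is sp2 in the enol.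

**Step 14**
Reactants: 18 β-diketone
Product: 19 C7a vinyl triflate
Conditions: Tf2O, i-Pr2NEt, CH2Cl2, −78 °C
Reagents that add atoms: trifluoromethanesulfonic anhydride, O=S(=O)(OS(=O)(=O)C(F)(F)F)C(F)(F)F
Why: Vinyl triflate formation by O-sulfonylation of the diketone enolate should occur on the ring oxygen, because six-membered 2-acyl ketones prefer the endocyclic enol, giving the C7a triflate with the tetrasubstituted C3a=C7a bond of the target.

**Step 15**
Reactants: 19 C7a vinyl triflate
Product: 20 target dimer
Conditions: Pd(PPh3)4 (cat.), CO (1 atm), Et3N, MeCN, 60 °C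
Reagents that add atoms: carbon monoxide, [C-]#[O+]
Why: Carbonylative enol lactonisation (oxidative addition of zerovalent palladium to the C7a–OTf bond, CO insertion, then 5-exo O-acylation of the amine-generated enolate of the C3 butyl ketone by the acylpalladium) closes ring B, and the Z butylidene is expected because the E isomer suffers allylic strain between C9 and the C4 methylene.

**Compound list**

1 | 3-oxocyclohex-1-ene-1-carboxylic acid | O=C1C=C(C(=O)O)CCC1 | starting material
2 | (R)-cyclohex-2-en-1-ol | O[C@@H]1CCCC=C1 | starting material
3 | (R)-cyclohex-2-en-1-yl 3-oxocyclohex-1-ene-1-carboxylate | O=C1C=C(C(=O)O[C@@H]2CCCC=C2)CCC1 | intermediate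
4 | keto lactone photoadduct: rings A, C and D fused 6-4-6 (C6–C7a', C7–C3a'), γ-lactone C3'(=O)–O–C7a bridging C3a' and C7, ketone at C7'; 7aR, ring A and C3' on one face of ring C, ring D on the other, H at C7a' cis to C3' | O=C1O[C@@H]2CCC[C@H]3[C@@H]2[C@@]14CCCC(=O)[C@H]34 | intermediate
5 | ketal lactone: C7' ethylene ketal of 4 | O=C1O[C@@H]2CCC[C@H]3[C@@H]2[C@@]14CCCC5(OCCO5)[C@H]34 | intermediate
6 | hydroxy butyl ketone: C7a–OH, pentanoyl group (C3' ketone, chain C8'–C11') on C3a', C7' ketal, ring C configured as in 4 | O[C@@H]1CCC[C@H]2[C@@H]1[C@]3(C(=O)CCCC)CCCC4(OCCO4)[C@H]23 | intermediate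
7 | silyl ether ketone: C7a tert-butyldimethylsilyl ether of 6 | CC(C)(C)[Si](C)(C)O[C@@H]1CCC[C@H]2[C@@H]1[C@]3(C(=O)CCCC)CCCC4(OCCO4)[C@H]23 | intermediate
8 | lithium Z-enolate of 7 (O2' and the propyl group cis on C3'=C8') | CC(C)(C)[Si](C)(C)O[C@@H]1CCC[C@H]2[C@@H]1[C@]3(/C([O-])=C/CCC)CCCC4(OCCO4)[C@H]23.[Li+] | intermediate
9 | Z-enol phenyl carbonate ketal: O2'–C(=O)OPh on the (Z)-C3'=C8' enol of 7 | CC(C)(C)[Si](C)(C)O[C@@H]1CCC[C@H]2[C@@H]1[C@]3(/C(OC(=O)Oc4ccccc4)=C/CCC)CCCC5(OCCO5)[C@H]23 | intermediate
10 | Z-enol phenyl carbonate ketone: 9 with the C7' ketone freed | CC(C)(C)[Si](C)(C)O[C@@H]1CCC[C@H]2[C@@H]1[C@]3(/C(OC(=O)Oc4ccccc4)=C/CCC)CCCC(=O)[C@H]23 | intermediate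
11 | sodium C7a' enolate of 10 (C7'(ONa)=C7a') | CC(C)(C)[Si](C)(C)O[C@@H]1CCC[C@H]2[C@@H]1[C@]3(/C(OC(=O)Oc4ccccc4)=C/CCC)CCCC([O-])=C23.[Na+] | intermediate
12 | β-keto enol lactone: ring E closed (C7a'–C1'), C7a' quaternary with C1' cis to C3', (Z)-butylidene at C3', ketone at C7', C7a–OTBS | CC(C)(C)[Si](C)(C)O[C@@H]1CCC[C@H]2[C@@H]1[C@]34CCCC(=O)[C@]23C(=O)O/C4=C\CCC | intermediate
13 | potassium C6' enolate of 12 (C6'=C7'–OK) | CC(C)(C)[Si](C)(C)O[C@@H]1CCC[C@H]2[C@@H]1[C@]34CCC=C([O-])[C@]23C(=O)O/C4=C\CCC.[K+] | intermediate
14 | enol triflate: C7'–OTf with C6'=C7' | CC(C)(C)[Si](C)(C)O[C@@H]1CCC[C@H]2[C@@H]1[C@]34CCC=C(OS(=O)(=O)C(F)(F)F)[C@]23C(=O)O/C4=C\CCC | intermediate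
15 | silyl ether with complete unit B (C6'=C7' alkene, ring E, (Z)-butylidene), C7a–OTBS | CC(C)(C)[Si](C)(C)O[C@@H]1CCC[C@H]2[C@@H]1[C@]34CCC=C[C@]23C(=O)O/C4=C\CCC | intermediate
16 | C7a alcohol from 15 | O[C@@H]1CCC[C@H]2[C@@H]1[C@]34CCC=C[C@]23C(=O)O/C4=C\CCC | intermediate
17 | ring A ketone (C7a=O) | O=C1CCC[C@H]2[C@@H]1[C@]34CCC=C[C@]23C(=O)O/C4=C\CCC | intermediate
18 | β-diketone: pentanoyl on C3a of 17, drawn as the ring enol C7a(OH)=C3a | OC1=C(C(=O)CCCC)CC[C@H]2[C@@H]1[C@]34CCC=C[C@]23C(=O)O/C4=C\CCC | intermediate
19 | C7a vinyl triflate (C3a=C7a, pentanoyl on C3a) | O=S(=O)(OC1=C(C(=O)CCCC)CC[C@H]2[C@@H]1[C@]34CCC=C[C@]23C(=O)O/C4=C\CCC)C(F)(F)F | intermediate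
20 | target dimer: (3Z,3'Z,6S,7R,3a'R,7a'S) [2+2] dimer of the 3-butylidene-dihydrophthalide, C6–C7a' and C7–C3a' bonds, ring A and ring E on one face of ring C, ring D on the other | CCC/C=C1\OC(=O)C2=C1CC[C@H]1[C@@H]2[C@]23CCC=C[C@]12C(=O)O/C3=C\CCC | target

**Totals**

Total step count: 15. Longest linear sequence: 15 steps (from 1 or 2 to 20).

**Steps most likely to fail**

Step 8. Enolisation toward the hindered ring-fusion methine C7a' may be too slow, so that the unproductive C6' enolate accumulates and intermolecular acyl transfer or cleavage of the carbonate takes over. The fallback enforces the regiochemistry instead of relying on equilibration. It sets out from 10: dehydrogenation with 2-iodoxybenzoic acid (DMSO, 70 °C) would give enone enol carbonate F1, whose only kinetically accessible proton (α' to the enone) is the one on C7a'. LiN(SiMe3)2 (THF, −78 → 0 °C) would then effect the same Dieckmann-type closure to enone keto lactone F2. Conjugate reduction with LiBH(s-Bu)3 and trapping of the resulting C6' enolate with PhNTf2 would return to the route at enol triflate 14.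

Step 2. The ester tether may stay in its extended s-trans conformation, so that the excited enone decays or dimerises before it meets the ring A alkene. The fallback uses an ether tether, which has no such bias. It sets out from 2: alkylation of its sodium alkoxide (NaH, THF, 0 °C) with 3-(bromomethyl)cyclohex-2-en-1-one (BrCC1=CC(=O)CCC1, assumed purchasable) would give allylic ether F3. Irradiation as in step 2 would give tetrahydrofuran photoadduct F4. Oxidation of the ether methylene C3' with RuCl3 (cat.)/NaIO4 would return to the route at keto lactone 4.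

Step 14. Sulfonylation may occur at the exocyclic acyl oxygen or at both oxygens, giving the wrong or a mixed vinyl triflate. The fallback places the halide on C7a before the side chain is completed. It sets out from 17: Vilsmeier–Haack-type bromoformylation (PBr3, DMF, CHCl3) would give bromo enal F5 (Br on C7a, CHO on C3a). Addition of n-BuMgBr (THF, −78 °C) to the aldehyde would give allylic alcohol F6, and Dess–Martin oxidation would give bromo enone F7. Carbonylative lactonisation under the conditions of step 15 would return to the route at 20.

**Further compounds**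

F1 | step 8 | enone enol carbonate (10 with C5'=C6') | CC(C)(C)[Si](C)(C)O[C@@H]1CCC[C@H]2[C@@H]1[C@]3(/C(OC(=O)Oc4ccccc4)=C/CCC)CC=CC(=O)[C@H]23
F2 | step 8 | enone keto lactone (12 with C5'=C6') | CC(C)(C)[Si](C)(C)O[C@@H]1CCC[C@H]2[C@@H]1[C@]34CC=CC(=O)[C@]23C(=O)O/C4=C\CCC
F3 | step 2 | allylic ether, 3-{[(R)-cyclohex-2-en-1-yloxy]methyl}cyclohex-2-en-1-one | O=C1C=C(CO[C@@H]2CCCC=C2)CCC1
F4 | step 2 | tetrahydrofuran photoadduct (4 with CH2 at C3') | C1O[C@@H]2CCC[C@H]3[C@@H]2[C@@]14CCCC(=O)[C@H]34
F5 | step 14 | bromo enal (Br on C7a, CHO on C3a, C3a=C7a) | BrC1=C(C=O)CC[C@H]2[C@@H]1[C@]34CCC=C[C@]23C(=O)O/C4=C\CCC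
F6 | step 14 | allylic alcohol (1-hydroxypentyl on C3a, carbinol centre unspecified) | BrC1=C(C(O)CCCC)CC[C@H]2[C@@H]1[C@]34CCC=C[C@]23C(=O)O/C4=C\CCC
F7 | step 14 | bromo enone (Br on C7a, pentanoyl on C3a) | BrC1=C(C(=O)CCCC)CC[C@H]2[C@@H]1[C@]34CCC=C[C@]23C(=O)O/C4=C\CCC
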